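**Strategy.** The oxolane is made by contracting an oxane. The feature exploited is the 2,4-dihydroxybenzoyl carbon on oxolane C3: it is treated as a former ring atom, a tertiary aryl carbinol that sat between the carbons that become C3 and C4. In the precursor, a 4-aryl-4-hydroxyoxan-3-yl mesylate, a semipinacol 1,2-shift moves the oxane C4–C5 bond onto C3 as mesylate leaves. One operation thus forms the oxolane C3–C4 bond, expels the carbinol carbon as the exocyclic aryl ketone, sets C3 by inversion and carries C4 across with retention. The oxane comes from a cis-selective hetero-Diels–Alder reaction, arylcerium addition and trans C-arylation of a glycal-type epoxide.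

Key step: step 9

Assumption: the catalyst antipodes named in steps 1 and 4 are those expected to attack the Re face of each aldehyde; if the sense proves opposite, the mirror-image catalyst is used.

Remark on numbering: the Why lines use one oxane numbering throughout, O1, C2 (4-benzyloxyphenyl carbon), C3, C4 (carbinol), C5 (side chain), C6 (2,4-bis(benzyloxy)phenyl carbon); compound names use IUPAC numbering.

**Step 1**
Reactants: 1 (E)-1-methoxy-3-(trimethylsilyloxy)buta-1,3-diene; 2 4-(benzyloxy)benzaldehyde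
Product: 4 (R,E)-5-[4-(benzyloxy)phenyl]-5-hydroxy-1-methoxypent-1-en-3-one, via silyl aldol ether 3 (not isolated)
Conditions: Ti(OiPr)4/(R)-BINOL (10 mol %), 4 Å MS, Et2O, −20 °C; then aq. citric acid, THF, 0 °C
Reagents that add atoms: none
Why: Catalytic asymmetric Mukaiyama aldol reaction in which the diene reacts as a silyl enol ether at its terminal CH2 and the chiral titanium Lewis acid directs attack to the Re face of the aldehyde, setting the (R)-carbinol; without strong acid the adduct should stay open-chain.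

**Step 2**
Reactants: 4 (R,E)-5-[4-(benzyloxy)phenyl]-5-hydroxy-1-methoxypent-1-en-3-one
Product: 5 (R,E)-5-[4-(benzyloxy)phenyl]-5-[(benzyloxy)methoxy]-1-methoxypent-1-en-3-one
Conditions: BOMCl, iPr2NEt, CH2Cl2, 0 °C → rt
Reagents that add atoms: benzyl chloromethyl ether, ClCOCc1ccccc1
Why: O-Alkylation of the secondary alcohol with a chloromethyl ether under amine base (acetal protection) leaves the vinylogous ester untouched, and the BOM group can later leave together with the benzyl ethers.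

**Step 3**
Reactants: 5 (R,E)-5-[4-(benzyloxy)phenyl]-5-[(benzyloxy)methoxy]-1-methoxypent-1-en-3-one
Product: 6 {[(1E,3Z,5R)-5-[4-(benzyloxy)phenyl]-5-[(benzyloxy)methoxy]-1-methoxypenta-1,3-dien-3-yl]oxy}trimethylsilane
Conditions: TMSOTf, Et3N, Et2O, 0 °C
Reagents that add atoms: trimethylsilyl trifluoromethanesulfonate, C[Si](C)(C)OS(=O)(=O)C(F)(F)F
Why: Soft enolisation and O-silylation at the only enolisable carbon should give the conjugated 2-silyloxydiene, the Z-enol silane (side chain "outside") being the thermodynamic isomer.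

**Step 4**
Reactants: 6 {[(1E,3Z,5R)-5-[4-(benzyloxy)phenyl]-5-[(benzyloxy)methoxy]-1-methoxypenta-1,3-dien-3-yl]oxy}trimethylsilane; 7 2,4-bis(benzyloxy)benzaldehyde
Product: 9 (2R,3S)-2-[2,4-bis(benzyloxy)phenyl]-3-{(R)-[4-(benzyloxy)phenyl][(benzyloxy)methoxy]methyl}-2,3-dihydro-4H-pyran-4-one, via all-cis cycloadduct 8 (not isolated)
Conditions: Rh2(R-BPTPI)4 (2 mol %), 4 Å MS, CH2Cl2, 0 °C → rt; then TFA (cat.), CH2Cl2, 0 °C
Reagents that add atoms: none
Why: Endo-selective hetero-Diels–Alder reaction in which the outside substituent of the diene terminus and the endo aldehyde aryl end up cis (C5/C6), while the chiral Rh(II) Lewis acid selects the Re face of the aldehyde, so both new centres are set under catalyst control relative to the existing carbinol; acid then eliminates methoxytrimethylsilane to the enone.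

**Step 5**
Reactants: 10 4-bromobenzene-1,3-diol
Product: 11 2,4-bis(benzyloxy)-1-bromobenzene
Conditions: BnBr, K2CO3, DMF, 60 °C
Reagents that add atoms: benzyl bromide, BrCc1ccccc1
Why: Williamson ether synthesis on both phenols.

**Step 6**
Reactants: 9 (2R,3S)-2-[2,4-bis(benzyloxy)phenyl]-3-{(R)-[4-(benzyloxy)phenyl][(benzyloxy)methoxy]methyl}-2,3-dihydro-4H-pyran-4-one; 11 2,4-bis(benzyloxy)-1-bromobenzene
Product: 14 (2R,3S,4S)-2,4-bis[2,4-bis(benzyloxy)phenyl]-3-{(R)-[4-(benzyloxy)phenyl][(benzyloxy)methoxy]methyl}-3,4-dihydro-2H-pyran-4-ol, via aryllithium 12 (not isolated), via arylcerium dichloride 13 (not isolated)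
Conditions: 11, n-BuLi, THF, −78 °C; anhydrous CeCl3, −78 °C; then 9, −78 °C; cold aq. NaHCO3 quench; product used at once
Reagents that add atoms: none
Why: Bromine–lithium exchange, transmetalation to cerium and 1,2-addition to the vinylogous ester carbonyl (the organocerium suppresses enolisation at C5); the aryl should enter C4 anti to the cis C5/C6 substituents, leaving the hydroxyl on their face.

**Step 7**
Reactants: 14 (2R,3S,4S)-2,4-bis[2,4-bis(benzyloxy)phenyl]-3-{(R)-[4-(benzyloxy)phenyl][(benzyloxy)methoxy]methyl}-3,4-dihydro-2H-pyran-4-ol; 15 [4-(benzyloxy)phenyl]magnesium bromide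
Product: 17 (2S,3S,4S,5S,6R)-4,6-bis[2,4-bis(benzyloxy)phenyl]-2-[4-(benzyloxy)phenyl]-5-{(R)-[4-(benzyloxy)phenyl][(benzyloxy)methoxy]methyl}oxane-3,4-diol, via glycal epoxide 16 (not isolated)
Conditions: DMDO (acetone), CH2Cl2, −40 → 0 °C, evaporate; then 15 (3 equiv), CuI (10 mol %), THF, −30 → 0 °C
Reagents that add atoms: dimethyldioxirane, CC1(C)OO1
Why: Glycal-type epoxidation of the enol ether anti to the pseudo-axial allylic aryl and syn to the hydroxyl, then copper-catalysed SN2 opening of the acetal-type epoxide at C2 with inversion by the aryl Grignard reagent, which sets the 2,3-trans aryl/hydroxyl pair and places the new aryl trans to the C6 aryl.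

**Step 8**
Reactants: 17 (2S,3S,4S,5S,6R)-4,6-bis[2,4-bis(benzyloxy)phenyl]-2-[4-(benzyloxy)phenyl]-5-{(R)-[4-(benzyloxy)phenyl][(benzyloxy)methoxy]methyl}oxane-3,4-diol
Product: 18 (2S,3S,4S,5S,6R)-4,6-bis[2,4-bis(benzyloxy)phenyl]-2-[4-(benzyloxy)phenyl]-5-{(R)-[4-(benzyloxy)phenyl][(benzyloxy)methoxy]methyl}-4-hydroxyoxan-3-yl methanesulfonate
Conditions: MsCl, pyridine, DMAP (cat.), CH2Cl2, 0 °C; product used without storage
Reagents that add atoms: methanesulfonyl chloride, CS(=O)(=O)Cl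
Why: Selective sulfonylation of the secondary equatorial alcohol; the tertiary benzylic hydroxyl is too hindered to react under these conditions.

**Step 9**
Reactants: 18 (2S,3S,4S,5S,6R)-4,6-bis[2,4-bis(benzyloxy)phenyl]-2-[4-(benzyloxy)phenyl]-5-{(R)-[4-(benzyloxy)phenyl][(benzyloxy)methoxy]methyl}-4-hydroxyoxan-3-yl methanesulfonate
Product: 19 [2,4-bis(benzyloxy)phenyl]{(2R,3R,4S,5R)-5-[2,4-bis(benzyloxy)phenyl]-2-[4-(benzyloxy)phenyl]-4-{(R)-[4-(benzyloxy)phenyl][(benzyloxy)methoxy]methyl}oxolan-3-yl}methanone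
Conditions: Et3Al (3 equiv), CH2Cl2, −78 → 0 °C; Rochelle salt work-up
Reagents that add atoms: none
Why: Et3Al turns the tertiary C4 hydroxyl into an aluminium alkoxide and activates the C3 mesylate; in the chair that holds the C2 aryl, the mesylate and the C5 side chain equatorial and the C6 aryl axial, the C4–C5 ring bond is antiperiplanar to C3–OMs and shifts from C4 to C3 as mesylate leaves, while C4 becomes the aryl ketone carbonyl. The closest known reaction type is the semipinacol (pinacol-type) rearrangement of 2-sulfonyloxy alcohols, used here as a ring contraction of a cyclic diol monosulfonate. The oxolane closes through the 1,2-shift itself (new C3–C5 bond, six to five ring atoms), not through a separate exo or endo cyclisation. The new ketone α-centre (oxolane C3) is set by stereospecific inversion at the mesylate carbon, the migrating carbon (oxolane C4) keeps its configuration, and oxolane C2 and C5 are not touched. The step needs the C5 shift in preference to aryl migration, epoxide formation or participation of the ring oxygen: the aryl and the oxygen on C4 are gauche to the leaving group, the cis (equatorial/axial) diol geometry cannot close an epoxide, and the alkoxide push should favour the C–C shift, while the non-basic, cold conditions protect the epimerisable C3 and the β-alkoxy ketone.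

**Step 10**
Reactants: 19 [2,4-bis(benzyloxy)phenyl]{(2R,3R,4S,5R)-5-[2,4-bis(benzyloxy)phenyl]-2-[4-(benzyloxy)phenyl]-4-{(R)-[4-(benzyloxy)phenyl][(benzyloxy)methoxy]methyl}oxolan-3-yl}methanone
Product: 20 (2,4-dihydroxyphenyl){(2R,3R,4R,5R)-5-(2,4-dihydroxyphenyl)-4-[(R)-hydroxy(4-hydroxyphenyl)methyl]-2-(4-hydroxyphenyl)oxolan-3-yl}methanone
Conditions: H2 (1 atm), Pd(OH)2/C, EtOAc–MeOH, rt, monitored closely
Reagents that add atoms: none
Why: Hydrogenolysis of the five aryl benzyl ethers and of the BOM benzyl group, whose hemiformal loses formaldehyde; under neutral conditions the benzylic ring C–O bonds, the secondary benzylic alcohol and the chelated aryl ketone should be reduced more slowly.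

**Compound list**
1 | (E)-1-methoxy-3-(trimethylsilyloxy)buta-1,3-diene | CO/C=C/C(=C)O[Si](C)(C)C | starting material
2 | 4-(benzyloxy)benzaldehyde | O=Cc1ccc(OCc2ccccc2)cc1 | starting material
3 | (R,E)-5-[4-(benzyloxy)phenyl]-1-methoxy-5-(trimethylsilyloxy)pent-1-en-3-one (not isolated) | CO/C=C/C(=O)C[C@@H](O[Si](C)(C)C)c1ccc(OCc2ccccc2)cc1 | intermediate
4 | (R,E)-5-[4-(benzyloxy)phenyl]-5-hydroxy-1-methoxypent-1-en-3-one | CO/C=C/C(=O)C[C@@H](O)c1ccc(OCc2ccccc2)cc1 | intermediate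
5 | (R,E)-5-[4-(benzyloxy)phenyl]-5-[(benzyloxy)methoxy]-1-methoxypent-1-en-3-one | CO/C=C/C(=O)C[C@@H](OCOCc1ccccc1)c1ccc(OCc2ccccc2)cc1 | intermediate
6 | {[(1E,3Z,5R)-5-[4-(benzyloxy)phenyl]-5-[(benzyloxy)methoxy]-1-methoxypenta-1,3-dien-3-yl]oxy}trimethylsilane | C[Si](C)(C)O/C(=C\[C@@H](OCOCc1ccccc1)c1ccc(OCc2ccccc2)cc1)/C=C/OC | intermediate
7 | 2,4-bis(benzyloxy)benzaldehyde | O=Cc1ccc(OCc2ccccc2)cc1OCc1ccccc1 | starting material
8 | 2,3,6-all-cis 2-[2,4-bis(benzyloxy)phenyl]-3-{(R)-[4-(benzyloxy)phenyl][(benzyloxy)methoxy]methyl}-6-methoxy-4-(trimethylsilyloxy)-3,6-dihydro-2H-pyran (not isolated) | O1[C@H](OC)C=C(O[Si](C)(C)C)[C@H]([C@@H](OCOCc2ccccc2)c2ccc(OCc3ccccc3)cc2)[C@@H]1c1ccc(OCc2ccccc2)cc1OCc1ccccc1 | intermediate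
9 | (2R,3S)-2-[2,4-bis(benzyloxy)phenyl]-3-{(R)-[4-(benzyloxy)phenyl][(benzyloxy)methoxy]methyl}-2,3-dihydro-4H-pyran-4-one (2,3-cis) | O1C=CC(=O)[C@H]([C@@H](OCOCc2ccccc2)c2ccc(OCc3ccccc3)cc2)[C@@H]1c1ccc(OCc2ccccc2)cc1OCc1ccccc1 | intermediate
10 | 4-bromobenzene-1,3-diol | Oc1ccc(Br)c(O)c1 | starting material
11 | 2,4-bis(benzyloxy)-1-bromobenzene | Brc1ccc(OCc2ccccc2)cc1OCc1ccccc1 | intermediate
12 | [2,4-bis(benzyloxy)phenyl]lithium (not isolated) | [Li]c1ccc(OCc2ccccc2)cc1OCc1ccccc1 | intermediate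
13 | [2,4-bis(benzyloxy)phenyl]cerium(III) dichloride (not isolated) | Cl[Ce](Cl)c1ccc(OCc2ccccc2)cc1OCc1ccccc1 | intermediate
14 | (2R,3S,4S)-2,4-bis[2,4-bis(benzyloxy)phenyl]-3-{(R)-[4-(benzyloxy)phenyl][(benzyloxy)methoxy]methyl}-3,4-dihydro-2H-pyran-4-ol (hydroxyl cis to the C3 side chain and the C2 aryl) | O1C=C[C@@](O)(c2ccc(OCc3ccccc3)cc2OCc2ccccc2)[C@H]([C@@H](OCOCc2ccccc2)c2ccc(OCc3ccccc3)cc2)[C@@H]1c1ccc(OCc2ccccc2)cc1OCc1ccccc1 | intermediate
15 | [4-(benzyloxy)phenyl]magnesium bromide | Br[Mg]c1ccc(OCc2ccccc2)cc1 | starting material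
16 | 5,6-epoxide of 14 (2,7-dioxabicyclo[4.1.0]heptane, oxirane oxygen cis to the hydroxyl; not isolated) | O1[C@@H]2O[C@@H]2[C@@](O)(c2ccc(OCc3ccccc3)cc2OCc2ccccc2)[C@H]([C@@H](OCOCc2ccccc2)c2ccc(OCc3ccccc3)cc2)[C@@H]1c1ccc(OCc2ccccc2)cc1OCc1ccccc1 | intermediate
17 | (2S,3S,4S,5S,6R)-4,6-bis[2,4-bis(benzyloxy)phenyl]-2-[4-(benzyloxy)phenyl]-5-{(R)-[4-(benzyloxy)phenyl][(benzyloxy)methoxy]methyl}oxane-3,4-diol | O1[C@@H](c2ccc(OCc3ccccc3)cc2)[C@H](O)[C@@](O)(c2ccc(OCc3ccccc3)cc2OCc2ccccc2)[C@H]([C@@H](OCOCc2ccccc2)c2ccc(OCc3ccccc3)cc2)[C@@H]1c1ccc(OCc2ccccc2)cc1OCc1ccccc1 | intermediate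
18 | (2S,3S,4S,5S,6R)-4,6-bis[2,4-bis(benzyloxy)phenyl]-2-[4-(benzyloxy)phenyl]-5-{(R)-[4-(benzyloxy)phenyl][(benzyloxy)methoxy]methyl}-4-hydroxyoxan-3-yl methanesulfonate | O1[C@@H](c2ccc(OCc3ccccc3)cc2)[C@H](OS(C)(=O)=O)[C@@](O)(c2ccc(OCc3ccccc3)cc2OCc2ccccc2)[C@H]([C@@H](OCOCc2ccccc2)c2ccc(OCc3ccccc3)cc2)[C@@H]1c1ccc(OCc2ccccc2)cc1OCc1ccccc1 | intermediate
19 | [2,4-bis(benzyloxy)phenyl]{(2R,3R,4S,5R)-5-[2,4-bis(benzyloxy)phenyl]-2-[4-(benzyloxy)phenyl]-4-{(R)-[4-(benzyloxy)phenyl][(benzyloxy)methoxy]methyl}oxolan-3-yl}methanone | O=C(c1ccc(OCc2ccccc2)cc1OCc1ccccc1)[C@@H]1[C@H]([C@@H](OCOCc2ccccc2)c2ccc(OCc3ccccc3)cc2)[C@H](c2ccc(OCc3ccccc3)cc2OCc2ccccc2)O[C@H]1c1ccc(OCc2ccccc2)cc1 | intermediate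
20 | (2,4-dihydroxyphenyl){(2R,3R,4R,5R)-5-(2,4-dihydroxyphenyl)-4-[(R)-hydroxy(4-hydroxyphenyl)methyl]-2-(4-hydroxyphenyl)oxolan-3-yl}methanone (CNP0244141.1) | O=C(c1ccc(O)cc1O)[C@@H]1[C@H]([C@@H](O)c2ccc(O)cc2)[C@H](c2ccc(O)cc2O)O[C@H]1c1ccc(O)cc1 | target

**Total step count:** 10. **Longest linear sequence:** 9 steps (1, 2, 3, 4, 6, 7, 8, 9, 10); step 5 is a one-step side branch.

**Steps most likely to fail**

1. Step 9. Mesylate may be lost without the C5 shift, because the ring oxygen is also antiperiplanar to the leaving group and may participate, or the tertiary benzylic C–O bond may ionise and eliminate; the new ketone α-centre may also epimerise. The fallback is a Wolff ring contraction that sets out from 9 and comes back at 19. Copper-catalysed conjugate addition of 15 to 9 (aryl trans to the C6 aryl) should give the 2,6-trans oxan-4-one F1. Trifluoroacetylation at the CH2 α-carbon (LiHMDS, CF3CO2CH2CF3) should give the trifluoroacetyl ketone F2, and detrifluoroacetylative diazo transfer (MsN3, Et3N) the α-diazo ketone F3. Photolysis in the presence of MeNHOMe contracts the ring through the ketene to the Weinreb amide F4, with C3 set by protonation from the less hindered face and open to equilibration. Aryllithium 12 then converts F4 into 19.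

2. Step 7. Epoxidation may leak to the other face, part of the opening may run through an SN1 path at the acetal carbon, and 14 may ionise (Ferrier-type) before it is epoxidised; each erodes the 2,3-trans and 2,6-trans relationships. The fallback sets out from 9 and comes back at 17. Conjugate addition of 15 with CuI/TMSCl should give the silyl enol ether F5 with the aryl trans to the C6 aryl, and Rubottom oxidation (DMDO) the α-hydroxy ketone F6. Arylcerium 13 adds to the ketone to give the diol F7 as a C3 epimer mixture. Dess–Martin oxidation of the secondary alcohol gives the ketol F8, and NaBH4 (axial hydride delivery) should give the equatorial C3 alcohol 17.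

3. Step 4. The cycloaddition may be slow with the electron-rich, ortho-substituted aldehyde, and a mismatched facial preference of the stereogenic diene terminus may lower endo and facial selectivity. The fallback sets out from 5 and comes back at 9. TiCl4/iPr2NEt should give the chelated Z-titanium enolate of 5 (BOM oxygen bound to titanium), which adds to 7 in a syn-aldol reaction on the enolate face anti to the aryl group of the chelate, giving the aldol F9. PPTS-catalysed oxa-Michael addition with loss of methanol then closes 9.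

**Further compounds**
F1 | step 9 | 2,6-trans-2-[2,4-bis(benzyloxy)phenyl]-6-[4-(benzyloxy)phenyl]-3-{(R)-[4-(benzyloxy)phenyl][(benzyloxy)methoxy]methyl}oxan-4-one (2,3-cis) | O1[C@@H](c2ccc(OCc3ccccc3)cc2)CC(=O)[C@H]([C@@H](OCOCc2ccccc2)c2ccc(OCc3ccccc3)cc2)[C@@H]1c1ccc(OCc2ccccc2)cc1OCc1ccccc1
F2 | step 9 | 5-(2,2,2-trifluoroacetyl) derivative of F1 | O1[C@@H](c2ccc(OCc3ccccc3)cc2)C(C(=O)C(F)(F)F)C(=O)[C@H]([C@@H](OCOCc2ccccc2)c2ccc(OCc3ccccc3)cc2)[C@@H]1c1ccc(OCc2ccccc2)cc1OCc1ccccc1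
F3 | step 9 | 5-diazo derivative of F1 | O1[C@@H](c2ccc(OCc3ccccc3)cc2)C(=[N+]=[N-])C(=O)[C@H]([C@@H](OCOCc2ccccc2)c2ccc(OCc3ccccc3)cc2)[C@@H]1c1ccc(OCc2ccccc2)cc1OCc1ccccc1
F4 | step 9 | (2R,3R,4S,5R)-5-[2,4-bis(benzyloxy)phenyl]-2-[4-(benzyloxy)phenyl]-4-{(R)-[4-(benzyloxy)phenyl][(benzyloxy)methoxy]methyl}-N-methoxy-N-methyloxolane-3-carboxamide | CON(C)C(=O)[C@@H]1[C@H]([C@@H](OCOCc2ccccc2)c2ccc(OCc3ccccc3)cc2)[C@H](c2ccc(OCc3ccccc3)cc2OCc2ccccc2)O[C@H]1c1ccc(OCc2ccccc2)cc1
F5 | step 7 | trimethylsilyl enol ether of F1 (enol double bond towards the CH carbon next to the 4-benzyloxyphenyl carbon) | O1[C@@H](c2ccc(OCc3ccccc3)cc2)C=C(O[Si](C)(C)C)[C@H]([C@@H](OCOCc2ccccc2)c2ccc(OCc3ccccc3)cc2)[C@@H]1c1ccc(OCc2ccccc2)cc1OCc1ccccc1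
F6 | step 7 | 5-hydroxy derivative of F1 (epimers at the carbinol carbon) | O1[C@@H](c2ccc(OCc3ccccc3)cc2)C(O)C(=O)[C@H]([C@@H](OCOCc2ccccc2)c2ccc(OCc3ccccc3)cc2)[C@@H]1c1ccc(OCc2ccccc2)cc1OCc1ccccc1
F7 | step 7 | C3 epimer mixture of diol 17 | O1[C@@H](c2ccc(OCc3ccccc3)cc2)C(O)[C@@](O)(c2ccc(OCc3ccccc3)cc2OCc2ccccc2)[C@H]([C@@H](OCOCc2ccccc2)c2ccc(OCc3ccccc3)cc2)[C@@H]1c1ccc(OCc2ccccc2)cc1OCc1ccccc1
F8 | step 7 | (2S,4S,5S,6R)-4,6-bis[2,4-bis(benzyloxy)phenyl]-2-[4-(benzyloxy)phenyl]-5-{(R)-[4-(benzyloxy)phenyl][(benzyloxy)methoxy]methyl}-4-hydroxyoxan-3-one | O1[C@@H](c2ccc(OCc3ccccc3)cc2)C(=O)[C@@](O)(c2ccc(OCc3ccccc3)cc2OCc2ccccc2)[C@H]([C@@H](OCOCc2ccccc2)c2ccc(OCc3ccccc3)cc2)[C@@H]1c1ccc(OCc2ccccc2)cc1OCc1ccccc1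
F9 | step 4 | (E,4S,5R)-5-[2,4-bis(benzyloxy)phenyl]-4-{(R)-[4-(benzyloxy)phenyl][(benzyloxy)methoxy]methyl}-5-hydroxy-1-methoxypent-1-en-3-one | CO/C=C/C(=O)[C@H]([C@@H](OCOCc1ccccc1)c1ccc(OCc2ccccc2)cc1)[C@@H](O)c1ccc(OCc2ccccc2)cc1OCc1ccccc1
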